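(The constants come from no measurement; the result is computed.)

Q sits in a stirred flask and turns into G, while X runs in at a steady rate, and we want to know how much X.G is standing when the run stops.

all flasks: Q 10 mM; time 2.5 d
- eta: X 2.50 equiv (fed, over 1.5 h)
- alpha: X 2.50 equiv (fed, over 3.0 h)
- theta: X 2.50 equiv (fed, over 6.0 h)
- beta: X 2.50 equiv (fed, over 12 h)
- zeta: X 2.50 equiv (fed, over 25 h)

    Q → G (k1 = 0.70 h⁻¹)
    X + G → X.G (k2 = 1.6 L mol⁻¹ h⁻¹)
    2 G → G2 (k3 = 5.0 L mol⁻¹ h⁻¹)
    X + X.G → X.X.G (k4 = 0.49 L mol⁻¹ h⁻¹)

- share of X.G in all that became X.G or G2 or X.X.G for eta, alpha, theta, beta, zeta, in this order
- how that number moves from the first to the last of them (rises all the way / falls all the way / falls, then rises / rises, then falls / hardly changes)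

- percentages count the Q that a species holds: one G2 counts as two
- for a step with 2 of a species take k times the square, and two of it per event
- "hardly changes" means that all values lie within two and a half points (for a concentration: within two and a half percent of the largest)
- run time (eta): 2.5 d

Q halves in 0.99 h, while G would halve by X in 0.72 d even with the whole charge of X present (a pseudo-first-order view), so G piles up first. Each G then stands at a fork: does X take it, or another G? X takes G at a rate of 1.6 L mol⁻¹ h⁻¹ times X times G, and pairing takes it at 2 times 5.0 L mol⁻¹ h⁻¹ times G squared. The two are equal at one level of G, which we call the even level, 4.00 mM with the whole charge of X. It lies below the 10 mM of G that Q can give, so pairing wins early and X wins late.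

How much reaches X? In eta the feed is short, so we count the whole charge as present. One G's chance of capture is the even level over the even level plus G, and summing this as G falls from 10 mM toward zero gives 50.1 %.

Does captured material stay? X.G meets X in turn, with a half-life of 2.4 d at the whole charge of X. As a rough date for the capture of a typical G, we take the 0.722 d in which G halves by X. The X.G made then has 1.78 d ahead of it, so about 59.3 % survives to 2.5 d, which leaves a share near 29.7 % for eta.

The even level follows the X present. In zeta, after 2 half-lives of Q, it is only 0.317 mM, against 7.50 mM of G released by then. X.G made after the feed in zeta has less of the run ahead of it, which pulls the other way, but we commit to a share that falls as the feed lengthens.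

The forecast gives 32 %, 31 %, 30 %, 27 % and 22 %, falls all the way, reasoning that “Slower feeding starves G of X during its most concentrated early period”.

The flask gives 31.0 %, 30.3 %, 28.7 %, 26.0 % and 22.1 %, falls all the way, with eta against our 29.7 %. In eta at 2.50 d, G stands at 0.421 mM, under the even level of 3.02 mM for the X then left, and X takes G 7.2 times as fast as pairing does, where that ratio was 0.54 at 0.0413 d. In zeta at the end of the feed, 1.04 d, G at 2.14 mM is already under the even level of 3.69 mM, but G2 by then holds 61.0 %, more than the 50.2 % that eta holds at 2.50 d.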